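**Plan**
Feature: ring B carries C2 at C1', the prenyl group at C3', the ring D oxygen at C4' and the ring D carbon C4'' at C5', and it shares its C4'–C5' edge with the six-membered pyran ring D (O–C2''Me2–C3''=C4''). A 1,3,4,5-substituted benzene fused to an oxacycle in this way is the footprint of an oxygen-tethered 1,7-diyne joined to one terminal alkyne.
Cuts: C3''=C4'' is first traced back to a C4'' carbinol. Then C4'–C5', C2'–C3' and C1'–C6' are cut together, giving an ynol ether diyne (C3'≡C4'–O–C2''–C3''–C4''–C5'≡C6'H) and an (S)-2-ethynylchromanone (C1'≡C2'H on C2). The diyne is cut further at C3'–CH2(prenyl), O–C4' and C4''–C5', and the alkyne at C2–C1'.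
Forward: rings A and C are bought as 5,7-dihydroxychromone, rings D and B close together in one cyclotrimerisation, and the ring D alkene is made in the last step.
Stereochemistry: C2 (S) is set by a CuI/chiral P,N-ligand alkynylation of the silyloxychromenylium ion and is then carried only through neutral or weakly acidic steps.
Oxidation level: C4'' travels as a silyl ether, because an alkynyl ether whose oxygen sits on an allylic carbon rearranges ([3,3]) to a ketene far below room temperature. C4'' is therefore a transient centre, used racemic and erased at the end.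

Key step: step 10

Remark: every compound with an sp3 C4'' is racemic (diyne series) or a mixture of both C4'' epimers (after the cycloaddition). The SMILES leave this centre open because the last step removes it.
Remark: the StackPhos antipode that sends the alkynyl group to the Re face of C2 (giving S) is to be fixed by a trial run. Both antipodes are accessible.
Remark: the five starting materials are taken as catalogue compounds. Ynol ethers are purified on Et3N-deactivated silica and stored cold.

**Step 1**
Reactants: 1 4,4-dimethoxy-2-methylbutan-2-ol; 2 trichloroethylene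
Product: 4 (E)-3-(1,2-dichloroethenyloxy)-1,1-dimethoxy-3-methylbutane, via dichloroacetylene 3 (not isolated)
Conditions: KH (2 equiv), THF, 0 °C; then 2, −50 °C → rt; H2O quench
Reagents that add atoms: none
Why: Base-induced loss of HCl from 2 gives 3 in solution and the potassium alkoxide of 1 adds to it in anti fashion (nucleophilic addition to a haloalkyne, first stage of the trichloroethylene route to ynol ethers); the acetal is inert to KH, and the substrate holds no silyl group that could migrate to the tertiary alkoxide.

**Step 2**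
Reactants: 4 (E)-3-(1,2-dichloroethenyloxy)-1,1-dimethoxy-3-methylbutane
Product: 5 (E)-3-(1,2-dichloroethenyloxy)-3-methylbutanal
Conditions: SiO2 / 10% aq. oxalic acid, CH2Cl2, rt
Reagents that add atoms: water, SMILES O
Why: Acid-catalysed acetal hydrolysis; the aliphatic dimethyl acetal should cleave much faster than the chlorine-deactivated enol ether is protonated, and the mild two-phase medium limits β-elimination to the enal.

**Step 3**
Reactants: 5 (E)-3-(1,2-dichloroethenyloxy)-3-methylbutanal; 6 ethynyltrimethylsilane
Product: 8 rac-(E)-5-(1,2-dichloroethenyloxy)-5-methyl-1-(trimethylsilyl)hex-1-yn-3-ol, via lithium trimethylsilylacetylide 7 (not isolated)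
Conditions: 6, n-BuLi, THF, −78 °C; then 5, −78 °C; H2O
Reagents that add atoms: none
Why: 1,2-Addition of a lithium acetylide to an aldehyde forms C4''–C5' and is fast at −78 °C relative to enolisation, so the β-alkoxy group should not be expelled; the carbinol centre C4'' is formed racemic on purpose.

**Step 4**
Reactants: 8 rac-(E)-5-(1,2-dichloroethenyloxy)-5-methyl-1-(trimethylsilyl)hex-1-yn-3-ol
Product: 9 rac-(E)-3-(tert-butyldimethylsilyloxy)-5-(1,2-dichloroethenyloxy)-5-methyl-1-(trimethylsilyl)hex-1-yne
Conditions: TBSCl, imidazole, DMF, rt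
Reagents that add atoms: tert-butyldimethylsilyl chloride (TBSCl), SMILES CC(C)(C)[Si](C)(C)Cl
Why: Standard silylation of a secondary propargylic alcohol; the tertiary oxygen is already capped as the vinyl ether, so no O-to-O silyl migration is possible here or later.

**Step 5**
Reactants: 9 rac-(E)-3-(tert-butyldimethylsilyloxy)-5-(1,2-dichloroethenyloxy)-5-methyl-1-(trimethylsilyl)hex-1-yne; 10 prenyl bromide (1-bromo-3-methylbut-2-ene)
Product: 13 rac-3-(tert-butyldimethylsilyloxy)-5-methyl-5-(5-methylhex-4-en-1-ynyloxy)-1-(trimethylsilyl)hex-1-yne, via chloroalkynyl ether 11 (not isolated), via lithium alkoxyacetylide 12 (not isolated)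
Conditions: n-BuLi (2.1 equiv), THF, −78 → −40 °C; then 10, DMPU, −78 °C → rt
Reagents that add atoms: none
Why: Second stage of the trichloroethylene route: deprotonation and loss of LiCl give 11, chlorine–lithium exchange gives 12, and SN2 alkylation of this acetylide by the primary allylic bromide forms the C3'–CH2 bond; the C-silyl and O-silyl groups tolerate n-BuLi at −78 °C.

**Step 6**
Reactants: 13 rac-3-(tert-butyldimethylsilyloxy)-5-methyl-5-(5-methylhex-4-en-1-ynyloxy)-1-(trimethylsilyl)hex-1-yne
Product: 14 rac-3-(tert-butyldimethylsilyloxy)-5-methyl-5-(5-methylhex-4-en-1-ynyloxy)hex-1-yne (ynol ether 1,7-diyne)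
Conditions: K2CO3, MeOH, 0 °C → rt
Reagents that add atoms: none
Why: Carbonate-promoted methanolysis of the C(sp)–SiMe3 bond; ynol ethers, the skipped enyne and a secondary TBS ether are stable to this mild base, and the temperature stays far below the retro-ene range of the tertiary ynol ether.

**Step 7**
Reactants: 15 5,7-dihydroxy-4H-chromen-4-one
Product: 16 5,7-bis(tert-butyldimethylsilyloxy)-4H-chromen-4-one
Conditions: TBSOTf (2.5 equiv), 2,6-lutidine, CH2Cl2, 0 °C → rt
Reagents that add atoms: tert-butyldimethylsilyl triflate (TBSOTf), SMILES CC(C)(C)[Si](C)(C)OS(=O)(=O)C(F)(F)F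
Why: O-Silylation with a silyl triflate, which is strong enough to cap the hydrogen-bonded 5-OH; silyl ethers are chosen because they are inert to the silyl triflate of step 8, whereas acetal-type groups on a cationic chromenylium ring would be shed.

**Step 8**
Reactants: 16 5,7-bis(tert-butyldimethylsilyloxy)-4H-chromen-4-one; 6 ethynyltrimethylsilane
Product: 20 (S)-5,7-bis(tert-butyldimethylsilyloxy)-2-[(trimethylsilyl)ethynyl]chroman-4-one, via silyloxychromenylium triflate 17 (not isolated), via copper acetylide 18 (not isolated), via trimethylsilyl enol ether 19 (not isolated)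
Conditions: CuI (5 mol %), StackPhos (6 mol %), TMSOTf, iPr2NEt, toluene, −20 °C; then 1 M HCl, THF, 0 °C
Reagents that add atoms: none
Why: Enantioselective copper-catalysed alkynylation of a chromone through its 4-silyloxychromenylium ion: TMSOTf turns 16 into 17, the ligand-bound acetylide 18 of monovalent copper adds to the Re face of C2 under control of the axially chiral P,N-ligand and so sets C2 as S, and brief mild acid hydrolyses enol ether 19 while sparing the aryl TBS ethers.

**Step 9**
Reactants: 20 (S)-5,7-bis(tert-butyldimethylsilyloxy)-2-[(trimethylsilyl)ethynyl]chroman-4-one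
Product: 21 (S)-5,7-bis(tert-butyldimethylsilyloxy)-2-ethynylchroman-4-one
Conditions: AgNO3 (10 mol %), acetone/H2O, rt, dark
Reagents that add atoms: none
Why: Silver-catalysed protiodesilylation of a trimethylsilylalkyne, a neutral method that spares aryl TBS ethers and avoids the base that would racemise C2 by retro-oxa-Michael ring opening.

**Step 10**
Reactants: 14 rac-3-(tert-butyldimethylsilyloxy)-5-methyl-5-(5-methylhex-4-en-1-ynyloxy)hex-1-yne; 21 (S)-5,7-bis(tert-butyldimethylsilyloxy)-2-ethynylchroman-4-one
Product: 23 (2S)-5,7-bis(tert-butyldimethylsilyloxy)-2-[4-(tert-butyldimethylsilyloxy)-2,2-dimethyl-8-(3-methylbut-2-enyl)chroman-6-yl]chroman-4-one (both C4'' epimers), via ruthenacyclopentadiene 22 (not isolated)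
Conditions: Cp*RuCl(cod) (5–10 mol %), ClCH2CH2Cl, rt, Ar; 14 (slight excess) added slowly by syringe pump to 21 and catalyst
Reagents that add atoms: none
Why: Cp*RuCl(cod) loses cod, and the divalent ruthenium fragment binds both triple bonds of 14 and couples them oxidatively to ruthenacyclopentadiene 22 (tetravalent ruthenium), which forms C4'–C5' and closes ring D as a six-membered oxacycle in an exo,exo-dig mode (C3' and C6' stay outside ring D, on the metal), the gem-dimethyl group at C2'' and the branched C4'' favouring the folded conformer. Alkyne 21 then coordinates and inserts at the unhindered Ru–C6' bond, and reductive elimination from the resulting ruthenacycloheptatriene closes ring B as the second six-membered ring, forming C1'–C6' and C2'–C3' and returning divalent ruthenium. The closest known reaction type is the Cp*RuCl(cod)-catalysed (2+2+2) cycloaddition of diynes substituted at one terminus with terminal alkynes, and diynes whose tether starts at an ynol ether or ynamide heteroatom are established partners in metal-catalysed cyclotrimerisation. No stereocentre is created; C2 and C4'' are spectators, and the neutral medium at room temperature stays clear of retro-oxa-Michael racemisation at C2 and of the retro-ene fragmentation that tertiary alkyl ynol ethers undergo on heating. The step needs regioselectivity, C1' bonding to C6' and C2' to C3', and this is secured by the repulsion between the prenyl-bearing metallacycle terminus under the Cp* ligand and the branched chromanone substituent, which therefore ends up meta to the prenyl group. It also needs cross- over self-cycloaddition, which slow addition of 14 secures by keeping the concentration of free diyne low.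

**Step 11**
Reactants: 23 (2S)-5,7-bis(tert-butyldimethylsilyloxy)-2-[4-(tert-butyldimethylsilyloxy)-2,2-dimethyl-8-(3-methylbut-2-enyl)chroman-6-yl]chroman-4-one
Product: 24 (2S)-5,7-dihydroxy-2-[4-hydroxy-2,2-dimethyl-8-(3-methylbut-2-enyl)chroman-6-yl]chroman-4-one (both C4'' epimers)
Conditions: HF·pyridine, pyridine, THF, 0 °C → rt
Reagents that add atoms: none
Why: Fluoride cleavage of all three silyl ethers in a weakly acidic, pyridine-buffered medium, in which no phenoxide forms, so the flavanone ring should not open and C2 should hold.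

**Step 12**
Reactants: 24 (2S)-5,7-dihydroxy-2-[4-hydroxy-2,2-dimethyl-8-(3-methylbut-2-enyl)chroman-6-yl]chroman-4-one
Product: 25 (2S)-5,7-dihydroxy-2-[2,2-dimethyl-8-(3-methylbut-2-enyl)-2H-chromen-6-yl]chroman-4-one (target)
Conditions: p-TsOH·H2O (5 mol %), toluene/THF, 50 °C, dilute
Reagents that add atoms: none
Why: Acid-catalysed E1 dehydration of a 2,2-dimethylchroman-4-ol, the standard entry to 2,2-dimethylchromenes: both epimers ionise to the same C4'' cation, which is stabilised by the ortho ring D oxygen and can lose a proton only from C3''; the alcohol ionises far more readily than the C2–O1 bond, and the prenyl group has no free ortho phenol to cyclise onto.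

**Compound list**
1 | 4,4-dimethoxy-2-methylbutan-2-ol | CC(C)(O)CC(OC)OC | starting material
2 | trichloroethylene | ClC=C(Cl)Cl | starting material
3 | dichloroacetylene (not isolated) | ClC#CCl | intermediate
4 | (E)-3-(1,2-dichloroethenyloxy)-1,1-dimethoxy-3-methylbutane | COC(CC(C)(C)O/C(Cl)=C\Cl)OC | intermediate
5 | (E)-3-(1,2-dichloroethenyloxy)-3-methylbutanal | O=CCC(C)(C)O/C(Cl)=C\Cl | intermediate
6 | ethynyltrimethylsilane | C#C[Si](C)(C)C | starting material
7 | lithium (trimethylsilyl)acetylide (not isolated) | [Li]C#C[Si](C)(C)C | intermediate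
8 | rac-(E)-5-(1,2-dichloroethenyloxy)-5-methyl-1-(trimethylsilyl)hex-1-yn-3-ol | C[Si](C)(C)C#CC(O)CC(C)(C)O/C(Cl)=C\Cl | intermediate
9 | rac-(E)-3-(tert-butyldimethylsilyloxy)-5-(1,2-dichloroethenyloxy)-5-methyl-1-(trimethylsilyl)hex-1-yne | C[Si](C)(C)C#CC(CC(C)(C)O/C(Cl)=C\Cl)O[Si](C)(C)C(C)(C)C | intermediate
10 | prenyl bromide (1-bromo-3-methylbut-2-ene) | CC(C)=CCBr | starting material
11 | rac-3-(tert-butyldimethylsilyloxy)-5-(chloroethynyloxy)-5-methyl-1-(trimethylsilyl)hex-1-yne (not isolated) | C[Si](C)(C)C#CC(CC(C)(C)OC#CCl)O[Si](C)(C)C(C)(C)C | intermediate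
12 | lithium alkoxyacetylide derived from 11 (not isolated) | C[Si](C)(C)C#CC(CC(C)(C)OC#C[Li])O[Si](C)(C)C(C)(C)C | intermediate
13 | rac-3-(tert-butyldimethylsilyloxy)-5-methyl-5-(5-methylhex-4-en-1-ynyloxy)-1-(trimethylsilyl)hex-1-yne | CC(C)=CCC#COC(C)(C)CC(C#C[Si](C)(C)C)O[Si](C)(C)C(C)(C)C | intermediate
14 | rac-3-(tert-butyldimethylsilyloxy)-5-methyl-5-(5-methylhex-4-en-1-ynyloxy)hex-1-yne | CC(C)=CCC#COC(C)(C)CC(C#C)O[Si](C)(C)C(C)(C)C | intermediate
15 | 5,7-dihydroxy-4H-chromen-4-one | O=c1ccoc2cc(O)cc(O)c12 | starting material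
16 | 5,7-bis(tert-butyldimethylsilyloxy)-4H-chromen-4-one | O=c1ccoc2cc(O[Si](C)(C)C(C)(C)C)cc(O[Si](C)(C)C(C)(C)C)c12 | intermediate
17 | 5,7-bis(tert-butyldimethylsilyloxy)-4-(trimethylsilyloxy)chromenylium triflate (not isolated) | C[Si](C)(C)Oc1cc[o+]c2cc(O[Si](C)(C)C(C)(C)C)cc(O[Si](C)(C)C(C)(C)C)c12.[O-]S(=O)(=O)C(F)(F)F | intermediate
18 | copper (trimethylsilyl)acetylide, ligand-bound, ligand not drawn (not isolated) | [Cu]C#C[Si](C)(C)C | intermediate
19 | (S)-5,7-bis(tert-butyldimethylsilyloxy)-4-(trimethylsilyloxy)-2-[(trimethylsilyl)ethynyl]-2H-chromene (not isolated) | C[Si](C)(C)C#C[C@@H]1C=C(O[Si](C)(C)C)c2c(O[Si](C)(C)C(C)(C)C)cc(O[Si](C)(C)C(C)(C)C)cc2O1 | intermediate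
20 | (S)-5,7-bis(tert-butyldimethylsilyloxy)-2-[(trimethylsilyl)ethynyl]chroman-4-one | C[Si](C)(C)C#C[C@@H]1CC(=O)c2c(O[Si](C)(C)C(C)(C)C)cc(O[Si](C)(C)C(C)(C)C)cc2O1 | intermediate
21 | (S)-5,7-bis(tert-butyldimethylsilyloxy)-2-ethynylchroman-4-one | C#C[C@@H]1CC(=O)c2c(O[Si](C)(C)C(C)(C)C)cc(O[Si](C)(C)C(C)(C)C)cc2O1 | intermediate
22 | Cp*RuCl ruthenacyclopentadiene of 14, Ru bonded to C3' and C6' (not isolated) | C[c-]1c(C)c(C)c(C)c1C.Cl[Ru+]1C(CC=C(C)C)=C2OC(C)(C)CC(O[Si](C)(C)C(C)(C)C)C2=C1 | intermediate
23 | (2S)-5,7-bis(tert-butyldimethylsilyloxy)-2-[4-(tert-butyldimethylsilyloxy)-2,2-dimethyl-8-(3-methylbut-2-enyl)chroman-6-yl]chroman-4-one, both C4'' epimers | CC(C)=CCc1cc([C@@H]2CC(=O)c3c(O[Si](C)(C)C(C)(C)C)cc(O[Si](C)(C)C(C)(C)C)cc3O2)cc2c1OC(C)(C)CC2O[Si](C)(C)C(C)(C)C | intermediate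
24 | (2S)-5,7-dihydroxy-2-[4-hydroxy-2,2-dimethyl-8-(3-methylbut-2-enyl)chroman-6-yl]chroman-4-one, both C4'' epimers | CC(C)=CCc1cc([C@@H]2CC(=O)c3c(O)cc(O)cc3O2)cc2c1OC(C)(C)CC2O | intermediate
25 | (2S)-5,7-dihydroxy-2-[2,2-dimethyl-8-(3-methylbut-2-enyl)-2H-chromen-6-yl]chroman-4-one | CC(C)=CCc1cc([C@@H]2CC(=O)c3c(O)cc(O)cc3O2)cc2c1OC(C)(C)C=C2 | target

**Step count**
- Total: 12 steps.
- Longest linear sequence: 9 steps (steps 1–6, then 10–12).
- The alkyne branch (steps 7–9) joins at step 10.

**Steps most likely to fail**

*Step 10.*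
- The diyne may consume itself by self-cycloaddition or oligomerisation.
- Oxidative coupling across the 1,7-tether may be too slow.
- The tertiary ynol ether may fragment to a ketene on the metal.
- The meta preference may erode.

The fallback takes ring B from a purchased arene and makes C2–C1' by asymmetric conjugate arylation. It sets out from 16 and comes back at 25. Purchased 4-bromophenol is C-prenylated at the ortho position as its sodium salt (NaH, 10, toluene) to give 4-bromo-2-(3-methylbut-2-enyl)phenol F1. Copper-catalysed O-alkylation with 3-chloro-3-methylbut-1-yne (CuCl2, DBU, MeCN) gives the aryl 1,1-dimethylpropargyl ether F2. Heating in N,N-diethylaniline triggers the cascade of aromatic Claisen rearrangement, hydrogen shift and 6π-electrocyclisation to 6-bromo-2,2-dimethyl-8-(3-methylbut-2-enyl)-2H-chromene F3. Bromine–lithium exchange (n-BuLi), B(OiPr)3 and aqueous acid give the chromenylboronic acid F4. Rhodium-catalysed asymmetric 1,4-addition of F4 to chromone 16 ([Rh(OH)(cod)]2, the antipode of an electron-poor chiral biaryl bisphosphine that gives 2S, toluene/H2O) gives the 5,7-bis-TBS ether of the target F5. Et3N·3HF in THF then gives 25.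

*Step 8.*
- The chromenylium ion, stabilised by two oxygen donors, is a weak electrophile, and its C4 silyloxy group is crowded by the 5-OTBS group, so conversion may stall.
- Facial selectivity with the small silylacetylene may be poor.

The fallback is a racemic addition of a stoichiometric acetylide followed by kinetic resolution. It sets out from 16 and comes back at 20. Chromone 16 is converted into 17 with TMSOTf in CH2Cl2 and treated at −78 °C with preformed 7. This gives the racemic silyl enol ether F6, which is hydrolysed on work-up to the racemic 2-alkynylchromanone F7. Asymmetric transfer hydrogenation with RuCl[(R,R)-TsDPEN](p-cymene) and HCO2H/Et3N is stopped near half conversion. By the usual aryl ketone model it should reduce the (R)-ketone to the cis-(2R,4R)-chroman-4-ol F8 and leave the (S)-ketone 20, which is separated by chromatography.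

*Step 5.*
- Attack at the tertiary end of the allylic bromide may compete.
- A proton may transfer from the doubly activated CH2 of the product to the acetylide, with drift to an allenyl ether.
- Chlorine–lithium exchange may be incomplete.

The fallback uses an isolable stannane and a palladium-catalysed allylation in place of the SN2 alkylation. It sets out from 9 and comes back at 13. Acetylide 12 is generated as in step 5 and quenched with Bu3SnCl to give the tributylstannyl ynol ether F9. Stille coupling of F9 with 10 (Pd2(dba)3, AsPh3, THF, rt) joins the alkynyl group to the primary terminus of the allyl ligand on divalent palladium and gives 13 under neutral conditions.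

**Further compounds**
F1 | step 10 | 4-bromo-2-(3-methylbut-2-enyl)phenol | CC(C)=CCc1cc(Br)ccc1O
F2 | step 10 | 4-bromo-1-(2-methylbut-3-yn-2-yloxy)-2-(3-methylbut-2-enyl)benzene | CC(C)=CCc1cc(Br)ccc1OC(C)(C)C#C
F3 | step 10 | 6-bromo-2,2-dimethyl-8-(3-methylbut-2-enyl)-2H-chromene | CC(C)=CCc1cc(Br)cc2c1OC(C)(C)C=C2
F4 | step 10 | [2,2-dimethyl-8-(3-methylbut-2-enyl)-2H-chromen-6-yl]boronic acid | CC(C)=CCc1cc(B(O)O)cc2c1OC(C)(C)C=C2
F5 | step 10 | (2S)-5,7-bis(tert-butyldimethylsilyloxy)-2-[2,2-dimethyl-8-(3-methylbut-2-enyl)-2H-chromen-6-yl]chroman-4-one | CC(C)=CCc1cc([C@@H]2CC(=O)c3c(O[Si](C)(C)C(C)(C)C)cc(O[Si](C)(C)C(C)(C)C)cc3O2)cc2c1OC(C)(C)C=C2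
F6 | step 8 | rac-5,7-bis(tert-butyldimethylsilyloxy)-4-(trimethylsilyloxy)-2-[(trimethylsilyl)ethynyl]-2H-chromene | C[Si](C)(C)C#CC1C=C(O[Si](C)(C)C)c2c(O[Si](C)(C)C(C)(C)C)cc(O[Si](C)(C)C(C)(C)C)cc2O1
F7 | step 8 | rac-5,7-bis(tert-butyldimethylsilyloxy)-2-[(trimethylsilyl)ethynyl]chroman-4-one | C[Si](C)(C)C#CC1CC(=O)c2c(O[Si](C)(C)C(C)(C)C)cc(O[Si](C)(C)C(C)(C)C)cc2O1
F8 | step 8 | (2R,4R)-5,7-bis(tert-butyldimethylsilyloxy)-2-[(trimethylsilyl)ethynyl]chroman-4-ol | C[Si](C)(C)C#C[C@H]1C[C@@H](O)c2c(O[Si](C)(C)C(C)(C)C)cc(O[Si](C)(C)C(C)(C)C)cc2O1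
F9 | step 5 | rac-3-(tert-butyldimethylsilyloxy)-5-methyl-5-[(tributylstannyl)ethynyloxy]-1-(trimethylsilyl)hex-1-yne | CCCC[Sn](CCCC)(CCCC)C#COC(C)(C)CC(C#C[Si](C)(C)C)O[Si](C)(C)C(C)(C)C
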